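The earlier runs and the new flask were computed on assumed constants; noise was put on by code.

A ratio of 1.51 in charged Zb separates the oak run from the elm run, and the bench rule that rate goes with catalyst promised the same ratio in the rate of making Zg. At 0.500 h the oak reading of Zg was 1.22 times the elm reading, less than the rule promised. I then followed one molecule: once it has left Za it need not yet be Zg. So I held the stage fixed instead of the time, and took the rate of making Zg, as a fraction of the Za charged, over stretches of the two runs centred on nearly the same Zg.

| setting | elm | oak | ash | flask |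
|---|---|---|---|---|
| Za | 2.1 M | 2.1 M | 2.1 M | 2.1 M |
| Zc | 1.68 M | 1.68 M | 0.84 M | 1.68 M |
| Zb | 73 mM | 110 mM | 52 mM | 52 mM |
| Zd | 27 mM | 27 mM | 27 mM | 27 mM |
| remark | run made earlier | run made earlier | run made earlier |  |

- elm (time / h: Zg / %): 0.167: 4.9; 0.500: 20.5; 0.833: 35.8; 1.33: 52.7; 2.00: 62.3; 2.50: 68.5; 3.00: 71.6
- oak (time / h: Zg / %): 0.500: 25.0; 1.00: 46.7; 1.33: 55.2; 2.00: 66.4; 2.50: 70.6; 3.00: 73.3
- ash (time / h: Zg / %): 0.250: 4.5; 0.500: 9.7; 0.833: 18.9; 1.50: 31.7; 3.00: 38.7

(readings scatter by 0.5 percentage points)

- what was read earlier has a scatter of 0.5 percentage points, one standard deviation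
- "the catalyst" is Zb with its forms; Zd is a second catalyst
- what has left Za counts as converted, also if it is not yet product

* apparent order in Zb when 30% of the Za are converted (percent change of the rate of making Zg for one percent more Zb charged)
* factor on the rate of making Zg when 30% of the Za are converted if Zb is charged twice over

| Run | Zb charged | Stretch of Zg | Rate |
|---|---|---|---|
| elm | 73 mM | 20.5% to 52.7% | 0.388 h⁻¹ |
| oak | 110 mM | 25.0% to 46.7% | 0.434 h⁻¹ |

The oak rate was 1.12 times the elm rate, a ratio smaller than the one at equal time, and here the bench rule stopped working. This gave 0.274, my equal-stage order: the logarithm of the rate ratio at equal Zg over the logarithm of the charge ratio. It is a rough reading, since each reading scatters by 0.5 percentage points, and it comes from higher charges and a later stage than the flask at 30% conversion. I still committed to it for the flask, so I reckoned a factor of 1.21 for a doubled charge of Zb, two raised to that apparent order.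

The forecast stood higher than my order, at 0.35 with a factor of 1.3, saying "This looks like saturation".

The flask gave an order of 0.23 and a factor of 1.14, against my 0.274 and 1.21.

    Za + Zb → Zb + Ze (k = 0.723 M⁻¹ min⁻¹)
    Zc + Zd + Ze → Zd + Zg (k = 0.671 M⁻² min⁻¹)
    2 Zb ⇌ Zf (K = 14.0 M⁻¹, k = 1.29 M⁻¹ min⁻¹)

In the flask at 0.501 h, Za had a half-life of 0.55 h by its step with Zb, and Ze, the intermediate, had one of 0.49 h by its step with Zc and Zd, while Ze was made 1.39 times faster than it was used up. At 0.400 h the flask held 29.7% Ze, more than its 13.2% Zg.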